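**Retrosynthetic overview**
1. Helilupolone 22 is the C2-acyl derivative of the triprenylated cyclohexanetrione 19, so the 3-phenylpropanoyl group is put on last by O-acylation and O-to-C acyl shift.
2. The ring of 19 is a 6,6-disubstituted cyclohexa-2,4-dienone (C1=O, C2=C3–O, C4=C5–O, quaternary C6 with two prenyl groups). It is the valence isomer of the dienylketene O=C1=C2–C3(OR)=C4(prenyl)–C5(OR')=C6(prenyl)2, and because C6 is fully substituted, the 6π closure C1–C6 cannot aromatise and gives the dienone core directly.
3. The dienylketene is made in the flask from cyclobutenone 13 and ethoxyacetylene 14 (4π opening, ketene–ynol ether [2+2], 4π opening). The four-membered ring is a temporary ring that is absent from the target.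
4. 13 comes from a [2+2] of diprenylketene (from diethyl malonate and prenyl bromide) with a prenyl-substituted siloxyalkyne (from ethynylmagnesium bromide and prenyl bromide).
5. Ring order: cyclobutenone (step 7), then the six-membered ring (step 8); the phenyl ring is bought with 20.

Key step: step 8

Remark: the target is achiral, and 19, 21 and 22 are mobile enol tautomers; each is written in the dienol form that matches the drawn target.

**Step 1**
Reactants: 1 diethyl malonate; 2 prenyl bromide (1-bromo-3-methylbut-2-ene)
Product: 3 diethyl 2,2-bis(3-methylbut-2-en-1-yl)propanedioate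
Conditions: NaH (2.2 equiv), 2 (2.2 equiv), THF, 0 °C → reflux
Reagents that add atoms: none
Why: Double SN2 alkylation of the malonate enolate (malonic ester synthesis) with an unhindered primary allylic bromide should go cleanly to the dialkylated ester, and no stereocentre is formed.

**Step 2**
Reactants: 3 diethyl 2,2-bis(3-methylbut-2-en-1-yl)propanedioate
Product: 4 2,2-bis(3-methylbut-2-en-1-yl)propanedioic acid
Conditions: KOH (excess), EtOH/H2O, reflux; then cold 1 M HCl to pH 2
Reagents that add atoms: potassium hydroxide [K+].[OH-]
Why: Saponification of the hindered diester needs hot alkali, which nothing else in the molecule resents, and brief cold acidification should free the diacid without touching the trisubstituted alkenes.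

**Step 3**
Reactants: 4 2,2-bis(3-methylbut-2-en-1-yl)propanedioic acid
Product: 5 5-methyl-2-(3-methylbut-2-en-1-yl)hex-4-enoic acid (diprenylacetic acid)
Conditions: neat, 160 °C, N2
Reagents that add atoms: none
Why: Thermal decarboxylation of a disubstituted malonic acid through the cyclic six-membered transition state (second half of the malonic ester synthesis) should give the α,α-dialkylacetic acid.

**Step 4**
Reactants: 5 5-methyl-2-(3-methylbut-2-en-1-yl)hex-4-enoic acid
Product: 6 5-methyl-2-(3-methylbut-2-en-1-yl)hex-4-enoyl chloride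
Conditions: (COCl)2 (1.3 equiv), DMF (cat.), CH2Cl2, 0 → 20 °C; evaporate
Reagents that add atoms: oxalyl chloride ClC(=O)C(=O)Cl
Why: Vilsmeier-type activation with oxalyl chloride/DMF forms the acid chloride at low temperature with only gaseous by-products, conditions that isolated trisubstituted alkenes are expected to tolerate.

**Step 5**
Reactants: 7 ethynylmagnesium bromide (THF solution); 2 prenyl bromide
Product: 8 5-methylhex-4-en-1-yne
Conditions: 7 (1.8 equiv), CuCl (5 mol%), THF, 0 → 50 °C; distil
Reagents that add atoms: none
Why: CuCl-catalysed allylic substitution of an alkynyl Grignard reagent at the primary carbon of prenyl bromide should give the skipped enyne, and the excess of acetylide suppresses double alkylation.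

**Step 6**
Reactants: 8 5-methylhex-4-en-1-yne
Product: 11 triisopropyl[(5-methylhex-4-en-1-yn-1-yl)oxy]silane, via lithium acetylide 9 (not isolated), via lithium ynolate 10 (not isolated)
Conditions: n-BuLi, THF, −78 °C; t-BuOOLi (from t-BuOOH and LiN(SiMe3)2), −78 → 0 °C; TIPSOTf, −78 → 20 °C
Reagents that add atoms: lithium tert-butyl peroxide [Li+].CC(C)(C)O[O-]; triisopropylsilyl trifluoromethanesulfonate CC(C)[Si](OS(=O)(=O)C(F)(F)F)(C(C)C)C(C)C
Why: Electrophilic oxygen transfer from the lithium peroxide to the lithium acetylide (acetylide oxygenation to an ynolate) followed by O-silylation with the bulky silyl triflate is the standard entry to 1-siloxy-1-alkynes.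

**Step 7**
Reactants: 6 5-methyl-2-(3-methylbut-2-en-1-yl)hex-4-enoyl chloride; 11 triisopropyl[(5-methylhex-4-en-1-yn-1-yl)oxy]silane
Product: 13 2,4,4-tris(3-methylbut-2-en-1-yl)-3-[(triisopropylsilyl)oxy]cyclobut-2-en-1-one, via diprenylketene 12 (not isolated)
Conditions: Et3N (1.5 equiv), toluene, 80 °C, slow addition of 6 to 11
Reagents that add atoms: none
Why: Dehydrochlorination gives the dialkylketene, which should undergo the polarity-controlled ketene–ynol ether [2+2] cycloaddition (nucleophilic alkyne carbon to the ketene carbonyl carbon) to the 3-siloxycyclobutenone; the ring sp3 carbon carries two identical prenyl groups, so no stereocentre arises.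

**Step 8**
Reactants: 13 2,4,4-tris(3-methylbut-2-en-1-yl)-3-[(triisopropylsilyl)oxy]cyclobut-2-en-1-one; 14 ethoxyacetylene
Product: 18 3-ethoxy-4,6,6-tris(3-methylbut-2-en-1-yl)-5-[(triisopropylsilyl)oxy]cyclohexa-2,4-dien-1-one, via vinylketene 15 (not isolated), via 4-alkenylcyclobutenone 16 (not isolated), via dienylketene 17 (not isolated)
Conditions: 14 (4 equiv), degassed toluene, hν (Pyrex-filtered medium-pressure Hg lamp), 20 °C; then 80 °C, dark
Reagents that add atoms: none
Why: Proposed new method: an interrupted vinylketene–alkyne annulation of the Danheiser benzannulation type, in which light opens 13 by 4π electrocyclic cleavage to vinylketene 15, the ynol ether adds to the ketene C=C in a [2+2] (its nucleophilic CH carbon to the ketene carbonyl carbon) to give 16, and at 80 °C 16 opens (4π) to dienylketene 17, which closes by thermal disrotatory 6π electrocyclisation between the ketene carbon and the diprenyl-substituted alkene terminus. The closest known reactions are the cyclobutenone/ynol ether benzannulation to resorcinol ethers and the thermal closure of dienylketenes to 6,6-disubstituted cyclohexa-2,4-dienones (the reverse of their photochemical ring opening); here the fully substituted terminus stops the cascade at the dienone. The transient four-membered ring of 16 closes by [2+2] cycloaddition and the six-membered ring by 6π electrocyclisation, a pericyclic and not an ionic acylation, which is why the bond should form at carbon and not at the enol oxygen and why a quaternary carbon can be made under neutral conditions. No stereocentre results, because the new quaternary carbon carries two identical prenyl groups and the stereocentre of racemic 16 is destroyed on ring opening. The step needs regioselective [2+2] (secured by the polarisation of the ynol ether, which places the ethoxy-bearing carbon next to the prenyl-bearing carbon), the geometry of 17 with the ketene carbon and the silyloxyvinyl group cis (the other isomer should reclose to 16 and reopen), and trapping of 15 faster than its 1,5-hydrogen shift or intramolecular ketene–alkene addition (favoured by excess ynol ether and by generating 15 with light at 20 °C).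

**Step 9**
Reactants: 18 3-ethoxy-4,6,6-tris(3-methylbut-2-en-1-yl)-5-[(triisopropylsilyl)oxy]cyclohexa-2,4-dien-1-one
Product: 19 3,5-dihydroxy-4,6,6-tris(3-methylbut-2-en-1-yl)cyclohexa-2,4-dien-1-one (dienol form of 2,2,4-triprenylcyclohexane-1,3,5-trione)
Conditions: 1 M HCl, degassed THF, 0 → 20 °C; use at once under N2
Reagents that add atoms: water O
Why: Dilute acid should cleave the vinylogous silyl ester and hydrolyse the β-ethoxy enone (enol ether hydrolysis by C-protonation, water addition and loss of ethanol) at room temperature, where isolated prenyl groups are expected to survive.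

**Step 10**
Reactants: 19 3,5-dihydroxy-4,6,6-tris(3-methylbut-2-en-1-yl)cyclohexa-2,4-dien-1-one; 20 3-phenylpropanoyl chloride
Product: 22 helilupolone, via enol ester 21 (not isolated)
Conditions: 20 (1.05 equiv), Et3N (2.2 equiv), CH2Cl2, 0 °C; then DMAP (0.2 equiv), 20 °C; 1 M HCl work-up
Reagents that add atoms: none
Why: O-acylation of the trione enolate followed by DMAP-mediated O-to-C acyl migration (enol ester rearrangement of cyclic 1,3-diones) should deliver the acyl group to the only unsubstituted carbon between two carbonyls, the chelated enolised β-triketone being the thermodynamic sink.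

**Compound list**
1 | diethyl malonate | CCOC(=O)CC(=O)OCC | starting material
2 | prenyl bromide (1-bromo-3-methylbut-2-ene) | CC(C)=CCBr | starting material
3 | diethyl 2,2-bis(3-methylbut-2-en-1-yl)propanedioate | CCOC(=O)C(CC=C(C)C)(CC=C(C)C)C(=O)OCC | intermediate
4 | 2,2-bis(3-methylbut-2-en-1-yl)propanedioic acid | OC(=O)C(CC=C(C)C)(CC=C(C)C)C(=O)O | intermediate
5 | 5-methyl-2-(3-methylbut-2-en-1-yl)hex-4-enoic acid | OC(=O)C(CC=C(C)C)CC=C(C)C | intermediate
6 | 5-methyl-2-(3-methylbut-2-en-1-yl)hex-4-enoyl chloride | ClC(=O)C(CC=C(C)C)CC=C(C)C | intermediate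
7 | ethynylmagnesium bromide | C#C[Mg]Br | starting material
8 | 5-methylhex-4-en-1-yne | C#CCC=C(C)C | intermediate
9 | lithium 5-methylhex-4-en-1-yn-1-ide | [Li]C#CCC=C(C)C | intermediate (not isolated)
10 | lithium 5-methylhex-4-en-1-yn-1-olate | [Li]OC#CCC=C(C)C | intermediate (not isolated)
11 | triisopropyl[(5-methylhex-4-en-1-yn-1-yl)oxy]silane | CC(C)=CCC#CO[Si](C(C)C)(C(C)C)C(C)C | intermediate
12 | diprenylketene (5-methyl-2-(3-methylbut-2-en-1-yl)hexa-1,4-dien-1-one) | O=C=C(CC=C(C)C)CC=C(C)C | intermediate (not isolated)
13 | 2,4,4-tris(3-methylbut-2-en-1-yl)-3-[(triisopropylsilyl)oxy]cyclobut-2-en-1-one | O=C1C(CC=C(C)C)=C(O[Si](C(C)C)(C(C)C)C(C)C)C1(CC=C(C)C)CC=C(C)C | intermediate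
14 | ethoxyacetylene | CCOC#C | starting material
15 | 7-methyl-2,4-bis(3-methylbut-2-en-1-yl)-3-[(triisopropylsilyl)oxy]octa-1,3,6-trien-1-one | O=C=C(CC=C(C)C)C(O[Si](C(C)C)(C(C)C)C(C)C)=C(CC=C(C)C)CC=C(C)C | intermediate (not isolated)
16 | racemic 3-ethoxy-4-(3-methylbut-2-en-1-yl)-4-{5-methyl-2-(3-methylbut-2-en-1-yl)-1-[(triisopropylsilyl)oxy]hexa-1,4-dien-1-yl}cyclobut-2-en-1-one | O=C1C=C(OCC)C1(CC=C(C)C)C(O[Si](C(C)C)(C(C)C)C(C)C)=C(CC=C(C)C)CC=C(C)C | intermediate (not isolated)
17 | (3E)-3-ethoxy-9-methyl-4,6-bis(3-methylbut-2-en-1-yl)-5-[(triisopropylsilyl)oxy]deca-1,3,5,8-tetraen-1-one | O=C=C/C(OCC)=C(/CC=C(C)C)C(O[Si](C(C)C)(C(C)C)C(C)C)=C(CC=C(C)C)CC=C(C)C | intermediate (not isolated)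
18 | 3-ethoxy-4,6,6-tris(3-methylbut-2-en-1-yl)-5-[(triisopropylsilyl)oxy]cyclohexa-2,4-dien-1-one | O=C1C=C(OCC)C(CC=C(C)C)=C(O[Si](C(C)C)(C(C)C)C(C)C)C1(CC=C(C)C)CC=C(C)C | intermediate
19 | 3,5-dihydroxy-4,6,6-tris(3-methylbut-2-en-1-yl)cyclohexa-2,4-dien-1-one | O=C1C=C(O)C(CC=C(C)C)=C(O)C1(CC=C(C)C)CC=C(C)C | intermediate
20 | 3-phenylpropanoyl chloride | O=C(Cl)CCc1ccccc1 | starting material
21 | 5-hydroxy-4,4,6-tris(3-methylbut-2-en-1-yl)-3-oxocyclohexa-1,5-dien-1-yl 3-phenylpropanoate | O=C1C=C(OC(=O)CCc2ccccc2)C(CC=C(C)C)=C(O)C1(CC=C(C)C)CC=C(C)C | intermediate (not isolated)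
22 | helilupolone (3,5-dihydroxy-4,6,6-tris(3-methylbut-2-en-1-yl)-2-(3-phenylpropanoyl)cyclohexa-2,4-dien-1-one) | CC(C)=CCC1=C(O)C(CC=C(C)C)(CC=C(C)C)C(=O)C(C(=O)CCc2ccccc2)=C1O | target

**Step count and risks**
Total: 10 steps. Longest linear sequence: 8 steps (1, 2, 3, 4, 7, 8, 9, 10).

Steps most likely to fail:

- **Step 8 (Proposed new method).** The vinylketene may leak away by 1,5-hydrogen shift or by intramolecular cycloaddition to a prenyl alkene before the ynol ether traps it. The crowded 6π closure may lag behind these leaks, and prolonged irradiation may degrade the product. The fallback uses known chemistry, sets out from 20 and comes back at 22. Phloroglucinol F1 (bought) is acylated with 20 under AlCl3 in CH2Cl2/nitrobenzene (Friedel–Crafts acylation) to give 1-(2,4,6-trihydroxyphenyl)-3-phenylpropan-1-one F2. Treating F2 with 2 (3.3 equiv) and NaOMe in MeOH at 0 °C should give two nuclear C-prenylations and a third, dearomatising C-prenylation at an already prenylated carbon, a reaction type established for acylphloroglucinols, and so 22.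

- **Step 7.** Dehydrochlorination of the α,α-dialkyl acid chloride is slow, so ketene dimerisation and decomposition of the acid-sensitive siloxyalkyne by the ammonium salt may outrun the cycloaddition. The fallback sets out from 6 and comes back at 13. Compound 6 is esterified with lithium 2,6-di-tert-butyl-4-methylphenoxide (THF) to the hindered aryl ester F3. Deprotonation with LiN(i-Pr)2 at −78 °C gives the ester enolate F4, and 11 is then added. On warming to 20 °C, F4 should expel the hindered phenoxide (E1cB) and release 12 free of ammonium salt, which 11 traps to give 13.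

- **Step 6.** Oxygen transfer to the acetylide may be incomplete, the skipped enyne may isomerise under base, or the ynolate may be silylated on carbon. The fallback sets out from 14 (with 2 and 6) and comes back at 13. Compound 14 is lithiated (n-BuLi, THF, −78 °C) to lithium ethoxyacetylide F5 and alkylated with 2 (DMPU) to 1-ethoxy-5-methylhex-4-en-1-yne F6. [2+2] cycloaddition of F6 with 12, generated from 6 as in step 7, should give 3-ethoxy-2,4,4-tris(3-methylbut-2-en-1-yl)cyclobut-2-en-1-one F7. Brief hydrolysis of this strained vinylogous ester (0.5 M HCl, THF, 20 °C) gives 2,2,4-tris(3-methylbut-2-en-1-yl)cyclobutane-1,3-dione F8. Silylation of its only possible enol with TIPSOTf/Et3N then gives 13.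

**Further compounds**
F1 | step 8 | phloroglucinol (benzene-1,3,5-triol, bought) | Oc1cc(O)cc(O)c1
F2 | step 8 | 1-(2,4,6-trihydroxyphenyl)-3-phenylpropan-1-one | O=C(CCc1ccccc1)c1c(O)cc(O)cc1O
F3 | step 7 | 2,6-di-tert-butyl-4-methylphenyl 5-methyl-2-(3-methylbut-2-en-1-yl)hex-4-enoate | Cc1cc(C(C)(C)C)c(OC(=O)C(CC=C(C)C)CC=C(C)C)c(C(C)(C)C)c1
F4 | step 7 | lithium enolate of F3 | [Li]OC(Oc1c(C(C)(C)C)cc(C)cc1C(C)(C)C)=C(CC=C(C)C)CC=C(C)C
F5 | step 6 | lithium ethoxyacetylide | [Li]C#COCC
F6 | step 6 | 1-ethoxy-5-methylhex-4-en-1-yne | CCOC#CCC=C(C)C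
F7 | step 6 | 3-ethoxy-2,4,4-tris(3-methylbut-2-en-1-yl)cyclobut-2-en-1-one | O=C1C(CC=C(C)C)=C(OCC)C1(CC=C(C)C)CC=C(C)C
F8 | step 6 | 2,2,4-tris(3-methylbut-2-en-1-yl)cyclobutane-1,3-dione | O=C1C(CC=C(C)C)C(=O)C1(CC=C(C)C)CC=C(C)C
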